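**Retrosynthetic overview**

1. Target 13 ⇒ chalcone 4-O-prenyl ether 11 by a final aromatic Claisen rearrangement; the prenyl group on O4 becomes the 1,1-dimethylallyl group at C5, the only free ortho carbon.
2. 11 ⇒ aryl–C(=O) bond: an (E)-enoyl anion equivalent (acylzirconocene chloride 9, made from alkyne 4, Cp2Zr(H)Cl and CO) plus 4-iodophenol 5 as the aryl electrophile; the E alkene comes from syn hydrozirconation.
3. Alkyne 4 ⇒ aldehyde 3 (one-carbon homologation) ⇒ 2,3,4-trihydroxybenzaldehyde 1 by two regioselective O-alkylations (prenyl on O4, then methyl on O2).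
4. No ring is formed: ring B is bought as 1 and ring A as 5.

Assumption: the target has no stereocentre, so "single enantiomer" is taken to mean the single (E) isomer of the enone.

**Route**

Step 1
Reactants: 1 2,3,4-trihydroxybenzaldehyde
Product: 2 2,3-dihydroxy-4-[(3-methylbut-2-en-1-yl)oxy]benzaldehyde
Conditions: prenyl bromide (1.05 equiv), NaHCO3 (1.5 equiv), DMF, 40 °C, Ar
Reagents that add atoms: prenyl bromide (1-bromo-3-methylbut-2-ene), CC(C)=CCBr
Why: Williamson ether synthesis under mono-anion control: the weak base ionises only the most acidic OH (C4, para to the formyl group; the C2 OH is held in a hydrogen bond to C=O and the C3 OH is not conjugated), and this phenoxide is alkylated by the SN2-reactive allylic bromide.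

Step 2
Reactants: 2 2,3-dihydroxy-4-[(3-methylbut-2-en-1-yl)oxy]benzaldehyde
Product: 3 3-hydroxy-2-methoxy-4-[(3-methylbut-2-en-1-yl)oxy]benzaldehyde
Conditions: MeI (1.1 equiv), K2CO3 (1.0 equiv), DMF, 0 °C → rt, Ar
Reagents that add atoms: iodomethane, CI
Why: Williamson methylation of the mono-anion: of the two remaining OH groups the C2 OH (ortho to and conjugated with the formyl group) is the more acidic, so one equivalent of carbonate gives the 2-phenoxide, which is methylated while the C3 OH stays free (mono-anions of catechol aldehydes alkylate at the more acidic oxygen).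

Step 3
Reactants: 3 3-hydroxy-2-methoxy-4-[(3-methylbut-2-en-1-yl)oxy]benzaldehyde
Product: 4 3-ethynyl-2-methoxy-6-[(3-methylbut-2-en-1-yl)oxy]phenol
Conditions: dimethyl (1-diazo-2-oxopropyl)phosphonate (1.3 equiv), K2CO3 (3 equiv), MeOH, 0 °C → rt, Ar
Reagents that add atoms: dimethyl (1-diazo-2-oxopropyl)phosphonate (Ohira–Bestmann reagent), CC(=O)C(=[N+]=[N-])P(=O)(OC)OC
Why: Seyferth–Gilbert homologation in the Ohira–Bestmann variant: methanolysis of the reagent gives the diazomethylphosphonate anion, which adds to the aldehyde, loses dimethyl phosphate and N2, and gives the terminal alkyne by 1,2-hydrogen shift of the alkylidene carbene; the phenol is only deprotonated and, being meta to the alkyne carbon, cannot cyclise onto it.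

Step 4
Reactants: 4 3-ethynyl-2-methoxy-6-[(3-methylbut-2-en-1-yl)oxy]phenol; 5 4-iodophenol
Product: 11 (E)-3-{3-hydroxy-2-methoxy-4-[(3-methylbut-2-en-1-yl)oxy]phenyl}-1-(4-hydroxyphenyl)prop-2-en-1-one, via alkyne silyl ether 6 (not isolated), via iodoarene silyl ether 7 (not isolated), via alkenylzirconocene chloride 8 (not isolated), via acylzirconocene chloride 9 (not isolated), via bis-silyl chalcone 10 (not isolated)
Conditions: 4 and, in a second flask, 5 (1.1 equiv): HMDS, cat. TMSCl, CH2Cl2, 40 °C, then evaporate; 6: Cp2Zr(H)Cl (1.2 equiv), CH2Cl2, rt; CO (1 atm), rt, then Ar purge; add 7 and PdCl2(PPh3)2 (5 mol %), toluene, rt → 40 °C; 10 % aq. citric acid, THF–MeOH, 0 °C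
Reagents that add atoms: carbon monoxide, [C-]#[O+]; hexamethyldisilazane, C[Si](C)(C)N[Si](C)(C)C (silicon only in 6, 7 and 10); Cp2Zr(H)Cl, [H][Zr](Cl)(C1C=CC=C1)C1C=CC=C1 (zirconium only in 8 and 9)
Why: Syn hydrozirconation of the terminal alkyne puts zirconium on the terminal carbon and fixes the E double bond, CO inserts into the Zr–C bond to give an acylzirconocene chloride whose carbonyl carbon is nucleophilic (an unmasked acyl anion), and palladium catalysis (oxidative addition of the aryl iodide, acyl transfer from zirconium to palladium, reductive elimination) joins this carbon to the electrophilic C–I carbon of ring A with retention of alkene geometry, relying on the known hydrozirconation–carbonylation and palladium-catalysed acylzirconocene–aryl iodide cross-coupling reaction types, while the transient trimethylsilyl ethers keep the phenols from protonating Zr–H and Zr–C bonds and are hydrolysed in the mild acid work-up.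

Step 5
Reactants: 11 (E)-3-{3-hydroxy-2-methoxy-4-[(3-methylbut-2-en-1-yl)oxy]phenyl}-1-(4-hydroxyphenyl)prop-2-en-1-one
Product: 13 (E)-3-[3,4-dihydroxy-2-methoxy-5-(2-methylbut-3-en-2-yl)phenyl]-1-(4-hydroxyphenyl)prop-2-en-1-one, via ortho-dienone 12 (not isolated)
Conditions: EtOH–H2O (4:1), sealed tube, 130 °C, Ar, dark
Reagents that add atoms: none
Why: Water-accelerated aromatic Claisen ([3,3]-sigmatropic) rearrangement: the prenyl group moves with allylic inversion to C5, the only unsubstituted ortho carbon (C3 carries OH and the para carbon carries the enone chain), and dienone 12 tautomerises to the catechol; no stereocentre is formed and the E enone is not touched.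

**Compound list**

1 | 2,3,4-trihydroxybenzaldehyde | O=Cc1ccc(O)c(O)c1O | starting material
2 | 2,3-dihydroxy-4-[(3-methylbut-2-en-1-yl)oxy]benzaldehyde | O=Cc1ccc(OCC=C(C)C)c(O)c1O | intermediate
3 | 3-hydroxy-2-methoxy-4-[(3-methylbut-2-en-1-yl)oxy]benzaldehyde | O=Cc1ccc(OCC=C(C)C)c(O)c1OC | intermediate
4 | 3-ethynyl-2-methoxy-6-[(3-methylbut-2-en-1-yl)oxy]phenol | C#Cc1ccc(OCC=C(C)C)c(O)c1OC | intermediate
5 | 4-iodophenol | Oc1ccc(I)cc1 | starting material
6 | {3-ethynyl-2-methoxy-6-[(3-methylbut-2-en-1-yl)oxy]phenoxy}trimethylsilane | C#Cc1ccc(OCC=C(C)C)c(O[Si](C)(C)C)c1OC | intermediate (not isolated)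
7 | (4-iodophenoxy)trimethylsilane | C[Si](C)(C)Oc1ccc(I)cc1 | intermediate (not isolated)
8 | chlorobis(cyclopentadienyl)[(E)-2-{2-methoxy-4-[(3-methylbut-2-en-1-yl)oxy]-3-(trimethylsilyloxy)phenyl}ethenyl]zirconium | Cl[Zr](/C=C/c1ccc(OCC=C(C)C)c(O[Si](C)(C)C)c1OC)(C1C=CC=C1)C1C=CC=C1 | intermediate (not isolated)
9 | chlorobis(cyclopentadienyl)[(E)-3-{2-methoxy-4-[(3-methylbut-2-en-1-yl)oxy]-3-(trimethylsilyloxy)phenyl}prop-2-enoyl]zirconium | Cl[Zr](C(=O)/C=C/c1ccc(OCC=C(C)C)c(O[Si](C)(C)C)c1OC)(C1C=CC=C1)C1C=CC=C1 | intermediate (not isolated)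
10 | (E)-3-{2-methoxy-4-[(3-methylbut-2-en-1-yl)oxy]-3-(trimethylsilyloxy)phenyl}-1-[4-(trimethylsilyloxy)phenyl]prop-2-en-1-one | C[Si](C)(C)Oc1ccc(cc1)C(=O)/C=C/c1ccc(OCC=C(C)C)c(O[Si](C)(C)C)c1OC | intermediate (not isolated)
11 | (E)-3-{3-hydroxy-2-methoxy-4-[(3-methylbut-2-en-1-yl)oxy]phenyl}-1-(4-hydroxyphenyl)prop-2-en-1-one | Oc1ccc(cc1)C(=O)/C=C/c1ccc(OCC=C(C)C)c(O)c1OC | intermediate
12 | (E)-3-[5-hydroxy-6-methoxy-3-(2-methylbut-3-en-2-yl)-4-oxocyclohexa-1,5-dien-1-yl]-1-(4-hydroxyphenyl)prop-2-en-1-one (racemic, transient) | C=CC(C)(C)C1C=C(/C=C/C(=O)c2ccc(O)cc2)C(OC)=C(O)C1=O | intermediate (not isolated)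
13 | (E)-3-[3,4-dihydroxy-2-methoxy-5-(2-methylbut-3-en-2-yl)phenyl]-1-(4-hydroxyphenyl)prop-2-en-1-one | C=CC(C)(C)c1cc(/C=C/C(=O)c2ccc(O)cc2)c(OC)c(O)c1O | target

**Count**

Total steps: 5. Longest linear sequence: 5 steps (1 → 2 → 3 → 4 → 11 → 13); 4-iodophenol 5 enters in step 4 without prior steps.

**Steps most likely to fail, with fallbacks**

Step 4 (acylzirconocene cross-coupling). Risks are slow coupling of the electron-rich aryl iodide, loss of CO from the acylpalladium intermediate, palladium-catalysed 1,4-addition of 9 to the product enone, and ionisation of the aryl prenyl ether by zerovalent palladium. The fallback replaces the acylzirconium by a classical dithiane acyl anion; it sets out from 3 and comes back at 11. Aldehyde 3 is treated with Me3S+ I− and NaH (2.2 equiv, DMSO–THF, 0 °C, Corey–Chaykovsky) to give racemic 2-methoxy-6-[(3-methylbut-2-en-1-yl)oxy]-3-(oxiran-2-yl)phenol F4. Commercial 4-(tert-butyldimethylsilyloxy)benzaldehyde and propane-1,3-dithiol (cat. I2, CH2Cl2) give tert-butyl[4-(1,3-dithian-2-yl)phenoxy]dimethylsilane F5. F5 is lithiated (n-BuLi, THF, −30 °C) and opens the lithium phenoxide of F4 (LiN(SiMe3)2, 1 equiv) at the terminal epoxide carbon to give racemic 3-(2-{2-[4-(tert-butyldimethylsilyloxy)phenyl]-1,3-dithian-2-yl}-1-hydroxyethyl)-2-methoxy-6-[(3-methylbut-2-en-1-yl)oxy]phenol F6. MeI and CaCO3 (aq. MeCN, 45 °C) unmask racemic 1-[4-(tert-butyldimethylsilyloxy)phenyl]-3-hydroxy-3-{3-hydroxy-2-methoxy-4-[(3-methylbut-2-en-1-yl)oxy]phenyl}propan-1-one F7. Cat. PPTS (CH2Cl2, rt) dehydrates this electron-rich benzylic alcohol to (E)-1-[4-(tert-butyldimethylsilyloxy)phenyl]-3-{3-hydroxy-2-methoxy-4-[(3-methylbut-2-en-1-yl)oxy]phenyl}prop-2-en-1-one F8, and TBAF/AcOH (THF, 0 °C) frees 11.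

Step 2 (2-O- versus 3-O-methylation). The 3-O-methyl isomer or the dimethyl ether may form. The fallback fixes the regiochemistry with a cyclic protecting group; it sets out from 1 and comes back at 3. Compound 1 is heated with dichlorodiphenylmethane (Ph2O, 170 °C) to give 4-hydroxy-2,2-diphenyl-1,3-benzodioxole-5-carbaldehyde F1, in which the 3,4-diol is ketalised and the chelated 2-OH stays free. MeI and K2CO3 (DMF, rt) give 4-methoxy-2,2-diphenyl-1,3-benzodioxole-5-carbaldehyde F2. AcOH–H2O (4:1, reflux) releases 3,4-dihydroxy-2-methoxybenzaldehyde F3, and prenyl bromide with KHCO3 (DMF, 40 °C) alkylates its more acidic 4-OH (para to the formyl group) to give 3.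

Step 5 (Claisen rearrangement on the free catechol chalcone). Risks are loss of the prenyl group, cyclisation of the new ortho-(1,1-dimethylallyl)phenol to a dihydrobenzofuran, and abnormal Claisen products. The fallback runs the rearrangement with in situ trapping; it sets out from 11 and comes back at 13. Compound 11 is acetylated (Ac2O, pyridine, rt) to 4-[(E)-3-{3-acetoxy-2-methoxy-4-[(3-methylbut-2-en-1-yl)oxy]phenyl}prop-2-enoyl]phenyl acetate F9. F9 is heated in Ac2O with NaOAc and N,N-diethylaniline (190 °C), so the phenol formed by the rearrangement is acetylated at once, giving 4-[(E)-3-[3,4-diacetoxy-2-methoxy-5-(2-methylbut-3-en-2-yl)phenyl]prop-2-enoyl]phenyl acetate F10. K2CO3 in MeOH (0 °C) removes the three acetates to give 13.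

**Further compounds**

F1 | step 2 | 4-hydroxy-2,2-diphenyl-1,3-benzodioxole-5-carbaldehyde | O=Cc1ccc2OC(c3ccccc3)(c3ccccc3)Oc2c1O
F2 | step 2 | 4-methoxy-2,2-diphenyl-1,3-benzodioxole-5-carbaldehyde | O=Cc1ccc2OC(c3ccccc3)(c3ccccc3)Oc2c1OC
F3 | step 2 | 3,4-dihydroxy-2-methoxybenzaldehyde | O=Cc1ccc(O)c(O)c1OC
F4 | step 4 | 2-methoxy-6-[(3-methylbut-2-en-1-yl)oxy]-3-(oxiran-2-yl)phenol (racemic) | COc1c(O)c(OCC=C(C)C)ccc1C1CO1
F5 | step 4 | tert-butyl[4-(1,3-dithian-2-yl)phenoxy]dimethylsilane | CC(C)(C)[Si](C)(C)Oc1ccc(cc1)C1SCCCS1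
F6 | step 4 | 3-(2-{2-[4-(tert-butyldimethylsilyloxy)phenyl]-1,3-dithian-2-yl}-1-hydroxyethyl)-2-methoxy-6-[(3-methylbut-2-en-1-yl)oxy]phenol (racemic) | COc1c(O)c(OCC=C(C)C)ccc1C(O)CC1(SCCCS1)c1ccc(O[Si](C)(C)C(C)(C)C)cc1
F7 | step 4 | 1-[4-(tert-butyldimethylsilyloxy)phenyl]-3-hydroxy-3-{3-hydroxy-2-methoxy-4-[(3-methylbut-2-en-1-yl)oxy]phenyl}propan-1-one (racemic) | COc1c(O)c(OCC=C(C)C)ccc1C(O)CC(=O)c1ccc(O[Si](C)(C)C(C)(C)C)cc1
F8 | step 4 | (E)-1-[4-(tert-butyldimethylsilyloxy)phenyl]-3-{3-hydroxy-2-methoxy-4-[(3-methylbut-2-en-1-yl)oxy]phenyl}prop-2-en-1-one | COc1c(O)c(OCC=C(C)C)ccc1/C=C/C(=O)c1ccc(O[Si](C)(C)C(C)(C)C)cc1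
F9 | step 5 | 4-[(E)-3-{3-acetoxy-2-methoxy-4-[(3-methylbut-2-en-1-yl)oxy]phenyl}prop-2-enoyl]phenyl acetate | CC(=O)Oc1ccc(cc1)C(=O)/C=C/c1ccc(OCC=C(C)C)c(OC(C)=O)c1OC
F10 | step 5 | 4-[(E)-3-[3,4-diacetoxy-2-methoxy-5-(2-methylbut-3-en-2-yl)phenyl]prop-2-enoyl]phenyl acetate | CC(=O)Oc1ccc(cc1)C(=O)/C=C/c1cc(C(C)(C)C=C)c(OC(C)=O)c(OC(C)=O)c1OC
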